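Take the easy step first: split the reagent.

- Saturday's: E 0.80 M; J 1.20 M; temperature 15 °C; time 6.0 min; volume of the second phase over the first 1.0
- Thursday's: E 0.80 M; J 1.20 M; temperature 5 °C; time 6.0 min; volume of the second phase over the first 1.0

    X ⇌ J, rate k1*([X] - [J]/K1) per volume of the first phase (K1 = 1.7, k1 = 0.143 s⁻¹)
    E + X → E.X (k2 = 0.00383 M⁻¹ s⁻¹, Ea2 = 47.0 kJ mol⁻¹)
    E.X ⇌ Z, rate k3*([E.X] - [Z]/K3) per volume of the first phase (K3 = 0.550, k3 = 0.00405 s⁻¹)
    E.X → L (k4 = 0.0296 s⁻¹, Ea4 = 77.0 kJ mol⁻¹)
    G ⇌ E.X, rate k5*(cs5 - [E.X]) while solid is left; crystals form when [E.X] > cs5 (cs5 = 0.44 M, k5 = 0.401 s⁻¹)
    (constants at 5 °C)

- E.X is meant together with its Z and G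
- in the second phase: J, Z; everything else is in the first
- charges count per volume of the first phase; a concentration in a rate is the amount of a species over the volume of its own phase; every rate counts per litre of the first phase
- solid, in amounts per volume of the solution: G
- at 5 °C the constants are as listed, elsewhere as the activation energies make them

- which of these there is most of at the end, counted by the E in it, Saturday's (L / E.X / E)
- which of these there is most of at the end, counted by the E in it, Thursday's (L / E.X / E)
- amount of the one of these that there is most of at the end, in percent of the E charged, Saturday's
- amount of the one of these that there is most of at the end, in percent of the E charged, Thursday's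

J is charged in the second phase, and E meets it in the first as X. With none used, the partition ratio puts X at 0.444 M. Saturday's rate constant for E with X stands 2.02 times Thursday's. The time constant of E against X held at the split level, call it the reagent time, is 4.84 min for Saturday's and 9.79 min for Thursday's. Transfer takes about 0.117 min, far less than that, so let X follow the split.

The bench rule calls this pseudo-first-order: E left is the exponential of minus time over reagent time. For Saturday's that gives 28.9%. But the rule needs X to hold still. Its border is r, the E charge over the reagent charge, far below 1, and here r is 0.667. Every E taken uses up reagent, so the X level falls.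

Integrate with that fall. Let w be the exponential of (r − 1) times time over reagent time. The part of E left is then (1 − r)·w/(1 − r·w). That gives 39.4% for Saturday's, more than the rule gave, and 59.5% for Thursday's.

Now follow what was taken. E.X drains to L with a time constant of 0.177 min on Saturday's and 0.563 min on Thursday's, far shorter than the run. So E.X holds about drain time over run time of what was taken, and L holds the rest. Thursday's E.X then stands near 0.0304 M, below the solubility of 0.44 M, so expect no crystals.

Commit: Saturday's ends with L at 58.8%. Thursday's ends with E at 59.5%.

The forecast gives L at 58% for Saturday's and E at 60% for Thursday's, holding that “E.X drains to L far faster than it forms”.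

Saturday's flask, 1.24 reagent times long, ends with L at 58.3% and E at 40.1%. Thursday's, 0.613 reagent times long, ends with E at 60.0% and L at 35.6%.

Now charge 2.0 M of E into Saturday's flask, time and all else held. The reagent charge and temperature stay, so the reagent time stays 4.84 min. But r becomes 1.67, and the reagent is now the limiting reagent. The same formula with the new r puts E left at 54.2%. That flask ends with most in E, at 54.9% of the charge, and L at 44.1%.

The rate constants were drawn at random within sensible limits; what happens was integrated by code.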